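# Proposed synthesis of CNP0307127.1 (17): arylative carbocyclisation route

Lignan numbering is used throughout: syringyl–C7(OH)–C8–C9–O–C9'–C8'–C7'–guaiacyl, with C8–C8' closing the ring. The target is (7S,8R,8'R), i.e. an (S)-carbinol on a (3R,4R)-trans-tetrahydrofuran.

## The problem

Target 17 is a 9,9'-epoxylignan: a tetrahydrofuran whose C8 carries the syringyl carbinol carbon C7 and whose C8' carries the guaiacylmethyl carbon C7', with three contiguous stereocentres and the two ring substituents trans. The oxygen-bearing ring carbons C9 and C9' are unsubstituted, so the ring has no acetal or lactone handle. The real task is the C8–C8' bond between two tertiary C–H centres, each next to an electron-rich arene. C8 lies alpha to C7, so while C7 is a ketone C8 is configurationally mobile, and the reduction that creates C7 can also select C8. Once C7 is a carbinol, its hydroxyl is homoallylic to an exocyclic C8'=C7' alkene and can deliver hydrogen to it, so C8' can be derived from C8. The p-hydroxybenzylic alcohol ionises to a quinone methide in acid or on heating (epimerisation, hydrogenolysis), and the free phenols are oxidation-prone; the phenols therefore stay benzylated to the last step and the C7 hydroxyl is made late under near-neutral conditions. The enabling feature is that C8 is both the alpha-carbon of an aryl ketone and the ring carbon bonded to C8', while C8'–C7' ends at the guaiacyl ring. This is the pattern left when a stabilised carbanion and an aryl group add across the triple bond of a propargyl ether (O–C9'–C8'≡C7'), closing the ring 5-exo. The extra ester that stabilises the carbanion can leave afterwards as CO2.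

## Retrosynthesis

**17 from 16.** The two O–benzyl bonds are cut last. Benzyl ethers survive strong base, TFA, zerovalent palladium and hydride transfer, and are removed by neutral hydrogenolysis. The forward step must spare the benzylic C7–O bond.

**16 from 15.** The C8'–H and C7'–H bonds are cut, giving homoallylic alcohol 15 with an exocyclic arylidene. Heterogeneous hydrogenation would add from the face opposite the C8 substituent and give the cis ring. A hydroxyl-directed cationic iridium catalyst adds from the same face and gives trans, so 15 needs only two stereocentres and the third is relayed. The alkene geometry of 15 is irrelevant to the outcome.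

**15 from 14.** The C7–H bond is cut, giving β,γ-unsaturated ketone 14, racemic and labile at C8. One asymmetric transfer hydrogenation with dynamic kinetic resolution is asked to set C7 by catalyst control and to choose C8. Reducing only after the alkene is saturated would meet a true racemate (C8' fixed) and cap the yield at one half.

**14 from 12 (through acid 13).** The C8–CO2 bond is restored. The ester is a traceless activator. It is a tert-butyl ester so that it leaves by acidolysis and thermal decarboxylation without base, because base would move the double bond into conjugation. The racemic quaternary C8 of 12 carries no lasting information.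

**12 from 8 and 10 (through enolate 11).** This is the key cut: C8–C8' and C7'–aryl. A palladium-catalysed arylative 5-exo-dig carbocyclisation makes the ring, both skeletal bonds and the second aryl attachment in one step. A stepwise route (alkyne arylation, then cyclisation onto an electron-rich aryl alkyne) risks 6-endo closure. Precursor 8 is an acyclic β-keto ester with no lasting stereocentre; 10 is a simple aryl iodide.

**8 from 7, and 7 from 3 and 5 (through dianion 6).** The C7–C8 bond is cut by an aldol disconnection, followed by oxidation. The alternative, alkoxymethylation of an aroylacetate with a chloromethyl propargyl ether, is set aside: ambident β-keto ester enolates tend to take such hard electrophiles on oxygen. A plain ester enolate has no such ambiguity, and the CH2–O–propargyl arm is already in place in 3.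

**3 from 1 and 2; 5 from 4; 10 from 9.** An oxa-Michael addition and two Williamson benzylations lead back to commercial materials.

## Roads not taken

**Alternative 1:** One-carbon linchpin at C7. The cuts are C7–C8 and C7–aryl on a preformed ring. Ring boronate A2 (boron on C8, chiral dicyclohexylethanediol ester) would be homologated with dichloromethyllithium A3, C8 migrating from boron to carbon under Lewis-acid assistance. The aryl Grignard reagent A4 would then add to boron and displace chloride with inversion to give benzylic boronate A1; oxidation with retention and debenzylation would finish.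
- Merits: C7 is set by the diol director, a dependable element that needs no labile neighbour, and the carbinol appears only in a mild final oxidation.
- Weak points: the step closes no ring and sets no ring stereocentre. A2 must already be a single trans enantiomer, so the C8/C8' problem is only moved upstream. Boron on C8 is beta to the ring oxygen, so the ate complexes can open the ring by beta-elimination. The director must match the existing C8 centre, and the electron-rich benzylic boronate A1 is prone to protodeboronation.
- Comparison: for the C7 centre this road is better founded than the chosen one, whose dynamic reduction is new for this ketone class. The chosen plan sets against it a single step that builds ring, skeleton and second arene from three simple pieces, and ten steps in all, which a route through A2 cannot match once A2 itself is counted.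

**Alternative 2:** Succinate dianion and an oxygen-centred bis-electrophile. The cuts are C8–C9 and C8'–C9'. The 1,4-dianion of di-(−)-menthyl succinate A5 (hindered lithium amide) would be alkylated twice by bis(bromomethyl) ether A6 to give the C2-symmetric trans diester A7.
- Merits: both ring stereocentres, relative and absolute, come in one step from a cheap auxiliary, and the two esters of A7 are homotopic, so the first functionalisation raises no regiochemical question.
- Weak points: A7 carries neither arene and both side chains are at the wrong oxidation level. One ester must become ArCH2 and the other ArCH(OH) with separate control of C7, with statistical loss at the first mono-addition and epimerisable centres next to carbonyl groups; at least eight further steps are foreseeable. A6 is a volatile, strongly carcinogenic bis-electrophile whose second alkylation competes with elimination.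
- Comparison: for the ring stereocentres this road is the safer one, since it uses auxiliary control and no dynamic resolution. The chosen plan sets against it convergence (both aryl groups arrive with the skeleton, no side-chain redox adjustments) and roughly half the length.

**Alternative 3:** Seven-to-five contraction of a vinyl acetal. The cut is C8–C9. Enantioenriched 4,5-dihydro-1,3-dioxepine A8, which already carries C8', would be ionised by a silyl triflate at the acetal C9–O(enol) bond; the enolate carbon C8 would recombine with the oxocarbenium carbon C9 to give aldehyde A9.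
- Merits: C8' is fixed before the key step (such acetals are accessible by asymmetric double-bond migration), C8 follows by equilibration next to the aldehyde, and the rearrangement is mild and catalytic.
- Weak points: the syringyl ring and C7 are still missing. Aryl-metal addition to the alpha-branched, epimerisable, beta-alkoxy aldehyde A9 offers little control at C7 and invites ring opening, so an oxidation/asymmetric reduction pair would follow. The ion-pair recombination can give cis/trans mixtures.
- Comparison: in stereochemical certainty this road is at least equal to the chosen one, because the ring centres are fixed before C7 is made and the last reduction acts on a configurationally defined substrate. The chosen plan sets against it that no C–C bond remains to be made after the key step, that both arenes and the ring arrive together, and that the C7 ketone is present from the start.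

Key step: step 6

Remark: intermediates 7, 8 and 11 to 14 are racemic (7 also a syn/anti mixture) and are written without configuration at the racemic centres; 15 is the first non-racemic compound.

## Route

Step 1
Reactants: 1 prop-2-yn-1-ol (propargyl alcohol); 2 tert-butyl acrylate
Product: 3 tert-butyl 3-(prop-2-yn-1-yloxy)propanoate
Conditions: NaH (5 mol %), 2 (1.2 equiv), THF, 0 °C to rt
Reagents that add atoms: none
Why: Base-catalysed oxa-Michael addition of the propargylic alkoxide to the acrylate; proton transfer regenerates the alkoxide and the tert-butyl ester resists transesterification.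

Step 2
Reactants: 4 4-hydroxy-3,5-dimethoxybenzaldehyde (syringaldehyde)
Product: 5 4-(benzyloxy)-3,5-dimethoxybenzaldehyde
Conditions: BnBr, K2CO3, DMF, 60 °C
Reagents that add atoms: benzyl bromide, BrCc1ccccc1
Why: Williamson ether synthesis on the phenoxide; benzyl is chosen because it survives amide bases, TFA, zerovalent palladium and hydride transfer and leaves by neutral hydrogenolysis.

Step 3
Reactants: 3 tert-butyl 3-(prop-2-yn-1-yloxy)propanoate; 5 4-(benzyloxy)-3,5-dimethoxybenzaldehyde
Product: 7 tert-butyl 3-[4-(benzyloxy)-3,5-dimethoxyphenyl]-3-hydroxy-2-[(prop-2-yn-1-yloxy)methyl]propanoate (racemic syn/anti mixture), via dilithium enolate-acetylide 6 (not isolated)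
Conditions: LiN(iPr)2 (2.1 equiv), THF, −78 °C; 5 (0.95 equiv), −78 °C, 15 min; AcOH, −78 °C
Reagents that add atoms: none
Why: Directed aldol addition of a lithium ester enolate; the second equivalent of base parks the acidic alkyne C–H as the acetylide so that enolisation is complete, the enolate adds to the aldehyde far faster than the acetylide at −78 °C, and the configuration of both new centres is irrelevant because C7 is oxidised next and C8 becomes a carbanion.

Step 4
Reactants: 7 tert-butyl 3-[4-(benzyloxy)-3,5-dimethoxyphenyl]-3-hydroxy-2-[(prop-2-yn-1-yloxy)methyl]propanoate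
Product: 8 tert-butyl 2-[4-(benzyloxy)-3,5-dimethoxybenzoyl]-3-(prop-2-yn-1-yloxy)propanoate (racemic)
Conditions: Dess–Martin periodinane, CH2Cl2, 0 °C to rt
Reagents that add atoms: none
Why: Dess–Martin oxidation of a secondary benzylic alcohol under non-basic conditions, which avoids retro-aldol cleavage and beta-elimination of the propargyloxy group and converges both diastereomers of 7 on one β-keto ester.

Step 5
Reactants: 9 4-iodo-2-methoxyphenol
Product: 10 1-(benzyloxy)-4-iodo-2-methoxybenzene
Conditions: BnBr, K2CO3, DMF, rt
Reagents that add atoms: benzyl bromide, BrCc1ccccc1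
Why: Williamson ether synthesis; the aryl iodide is untouched by carbonate base.

Step 6
Reactants: 8 tert-butyl 2-[4-(benzyloxy)-3,5-dimethoxybenzoyl]-3-(prop-2-yn-1-yloxy)propanoate; 10 1-(benzyloxy)-4-iodo-2-methoxybenzene
Product: 12 tert-butyl 3-[4-(benzyloxy)-3,5-dimethoxybenzoyl]-4-[(Z)-4-(benzyloxy)-3-methoxybenzylidene]tetrahydrofuran-3-carboxylate (racemic), via potassium enolate 11 (not isolated)
Conditions: KOtBu (1.0 equiv), DMSO/THF, rt; then 10 (1.2 equiv), Pd(PPh3)4 (5 mol %), 45 °C
Reagents that add atoms: none
Why: Deprotonation gives the soft potassium enolate 11, and oxidative addition of 10 to zerovalent palladium gives ArPd(PPh3)2I (divalent palladium), which binds the terminal alkyne of 11. The enolate carbon C8 attacks the internal alkyne carbon C8' from the face opposite the metal (anti carbopalladation), and reductive elimination from the alkenyl(aryl)palladium intermediate joins C7' to the arene and returns zerovalent palladium. The closest known reaction type is the palladium-catalysed arylative cyclisation of alkyne-tethered malonate and β-keto ester carbanions with aryl halides, which gives arylidene tetrahydrofurans. The ring closes in the 5-exo-dig mode; 6-endo attack is geometrically disfavoured for the three-atom tether and attack through the enolate oxygen would need a seven-membered ring. The one new stereocentre, quaternary C8, forms without control and needs none, since it is erased in step 7; the Z geometry (aryl trans to C8) follows from anti addition and is in any case lost in step 9. The selectivity that matters is carbocyclisation over direct alkyne–aryl coupling and over loss of propargyl alkoxide by retro-oxa-Michael cleavage; the absence of copper salts, the pre-formed stoichiometric enolate in DMSO and the irreversible C–C bond formation, which drains the reversible fragmentation, should secure it. Exactly one equivalent of base is used so that no free alkoxide remains to cleave the non-enolisable β-keto ester product.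

Step 7
Reactants: 12 tert-butyl 3-[4-(benzyloxy)-3,5-dimethoxybenzoyl]-4-[(Z)-4-(benzyloxy)-3-methoxybenzylidene]tetrahydrofuran-3-carboxylate
Product: 14 [4-(benzyloxy)-3,5-dimethoxyphenyl]{4-[(Z)-4-(benzyloxy)-3-methoxybenzylidene]tetrahydrofuran-3-yl}methanone (racemic), via beta-keto acid 13 (not isolated)
Conditions: TFA/CH2Cl2 (1:4), 0 °C, 1 h; evaporate; PhMe, 60 °C
Reagents that add atoms: none
Why: Acidolysis of the tert-butyl ester (loss of 2-methylpropene) and thermal decarboxylation of the β-keto acid through a cyclic six-membered transition state; the dienol so formed should ketonise at C8 under kinetic control to the β,γ-unsaturated ketone, and short cold acid exposure followed by neutral warming is meant to keep the double bond out of conjugation.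

Step 8
Reactants: 14 [4-(benzyloxy)-3,5-dimethoxyphenyl]{4-[(Z)-4-(benzyloxy)-3-methoxybenzylidene]tetrahydrofuran-3-yl}methanone
Product: 15 (S)-[4-(benzyloxy)-3,5-dimethoxyphenyl]{(3R,4Z)-4-[4-(benzyloxy)-3-methoxybenzylidene]tetrahydrofuran-3-yl}methanol
Conditions: RuCl[(S,S)-TsDPEN](p-cymene) (3 mol %), HCO2H/Et3N (5:2), DMF, 30 °C
Reagents that add atoms: none
Why: Proposed new method: the closest known reaction type is Noyori-type asymmetric transfer hydrogenation with dynamic kinetic resolution of configurationally labile alpha-branched aryl ketones (benzoins, alpha-aryl ketones, alpha-substituted β-keto esters), not yet shown for a β,γ-unsaturated ketone; here C8–H is doubly activated (alpha to the aryl ketone and allylic to the styrenyl alkene), so the amine of the medium should racemise 14 through its dienol faster than hydride is transferred, the (S,S) catalyst fixes C7 as S through its aryl/arene CH–π preference as for acetophenones, and only the 8R enantiomer can place the bulky sp2 carbon C8' anti to the incoming hydride (Felkin–Anh) in that same transition state, so it is drained to (7S,8R)-15, while the outer-sphere hydride transfer leaves the alkene alone.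

Step 9
Reactants: 15 (S)-[4-(benzyloxy)-3,5-dimethoxyphenyl]{(3R,4Z)-4-[4-(benzyloxy)-3-methoxybenzylidene]tetrahydrofuran-3-yl}methanol
Product: 16 (S)-[4-(benzyloxy)-3,5-dimethoxyphenyl]{(3R,4R)-4-[4-(benzyloxy)-3-methoxybenzyl]tetrahydrofuran-3-yl}methanol
Conditions: [Ir(cod)(PCy3)(py)]PF6 (5 mol %), H2 (1 atm), CH2Cl2, rt
Reagents that add atoms: none
Why: Hydroxyl-directed homogeneous hydrogenation of a homoallylic alcohol; the C7 hydroxyl binds iridium and hydrogen is delivered to the alkene face that carries the C8 substituent, so the new C8'–H is cis to that substituent and the arylmethyl group ends trans (8'R); the catalyst does not cleave benzyl ethers.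

Step 10
Reactants: 16 (S)-[4-(benzyloxy)-3,5-dimethoxyphenyl]{(3R,4R)-4-[4-(benzyloxy)-3-methoxybenzyl]tetrahydrofuran-3-yl}methanol
Product: 17 4-{(S)-hydroxy[(3R,4R)-4-(4-hydroxy-3-methoxybenzyl)tetrahydrofuran-3-yl]methyl}-2,6-dimethoxyphenol (CNP0307127.1)
Conditions: H2 (1 atm), Pd/C (10 wt %), EtOAc, rt, stopped after uptake of 2 equiv
Reagents that add atoms: none
Why: Hydrogenolysis of the two aryl benzyl ethers under neutral conditions at low pressure, where O–benzyl cleavage should be much faster than cleavage of the benzylic C7–OH bond; no stereocentre is touched.

## Compound list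

1 | prop-2-yn-1-ol (propargyl alcohol) | C#CCO | starting material
2 | tert-butyl acrylate | C=CC(=O)OC(C)(C)C | starting material
3 | tert-butyl 3-(prop-2-yn-1-yloxy)propanoate | C#CCOCCC(=O)OC(C)(C)C | intermediate
4 | 4-hydroxy-3,5-dimethoxybenzaldehyde (syringaldehyde) | COc1cc(C=O)cc(OC)c1O | starting material
5 | 4-(benzyloxy)-3,5-dimethoxybenzaldehyde | COc1cc(C=O)cc(OC)c1OCc1ccccc1 | intermediate
6 | dilithium enolate-acetylide of 3 (not isolated) | [Li+].[Li+].[C-]#CCOCC=C([O-])OC(C)(C)C | intermediate
7 | tert-butyl 3-[4-(benzyloxy)-3,5-dimethoxyphenyl]-3-hydroxy-2-[(prop-2-yn-1-yloxy)methyl]propanoate (racemic, syn/anti mixture) | C#CCOCC(C(=O)OC(C)(C)C)C(O)c1cc(OC)c(OCc2ccccc2)c(OC)c1 | intermediate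
8 | tert-butyl 2-[4-(benzyloxy)-3,5-dimethoxybenzoyl]-3-(prop-2-yn-1-yloxy)propanoate (racemic) | C#CCOCC(C(=O)OC(C)(C)C)C(=O)c1cc(OC)c(OCc2ccccc2)c(OC)c1 | intermediate
9 | 4-iodo-2-methoxyphenol | COc1cc(I)ccc1O | starting material
10 | 1-(benzyloxy)-4-iodo-2-methoxybenzene | COc1cc(I)ccc1OCc1ccccc1 | intermediate
11 | potassium enolate of 8 (not isolated) | [K+].C#CCOCC(C(=O)OC(C)(C)C)=C([O-])c1cc(OC)c(OCc2ccccc2)c(OC)c1 | intermediate
12 | tert-butyl 3-[4-(benzyloxy)-3,5-dimethoxybenzoyl]-4-[(Z)-4-(benzyloxy)-3-methoxybenzylidene]tetrahydrofuran-3-carboxylate (racemic) | COc1cc(/C=C2\COCC2(C(=O)OC(C)(C)C)C(=O)c2cc(OC)c(OCc3ccccc3)c(OC)c2)ccc1OCc1ccccc1 | intermediate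
13 | 3-[4-(benzyloxy)-3,5-dimethoxybenzoyl]-4-[(Z)-4-(benzyloxy)-3-methoxybenzylidene]tetrahydrofuran-3-carboxylic acid (racemic, not isolated) | COc1cc(/C=C2\COCC2(C(=O)O)C(=O)c2cc(OC)c(OCc3ccccc3)c(OC)c2)ccc1OCc1ccccc1 | intermediate
14 | [4-(benzyloxy)-3,5-dimethoxyphenyl]{4-[(Z)-4-(benzyloxy)-3-methoxybenzylidene]tetrahydrofuran-3-yl}methanone (racemic, C8 labile) | COc1cc(/C=C2\COCC2C(=O)c2cc(OC)c(OCc3ccccc3)c(OC)c2)ccc1OCc1ccccc1 | intermediate
15 | (S)-[4-(benzyloxy)-3,5-dimethoxyphenyl]{(3R,4Z)-4-[4-(benzyloxy)-3-methoxybenzylidene]tetrahydrofuran-3-yl}methanol | COc1cc(/C=C2\COC[C@@H]2[C@H](O)c2cc(OC)c(OCc3ccccc3)c(OC)c2)ccc1OCc1ccccc1 | intermediate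
16 | (S)-[4-(benzyloxy)-3,5-dimethoxyphenyl]{(3R,4R)-4-[4-(benzyloxy)-3-methoxybenzyl]tetrahydrofuran-3-yl}methanol | COc1cc(C[C@H]2COC[C@@H]2[C@H](O)c2cc(OC)c(OCc3ccccc3)c(OC)c2)ccc1OCc1ccccc1 | intermediate
17 | 4-{(S)-hydroxy[(3R,4R)-4-(4-hydroxy-3-methoxybenzyl)tetrahydrofuran-3-yl]methyl}-2,6-dimethoxyphenol | COc1cc(C[C@H]2COC[C@@H]2[C@H](O)c2cc(OC)c(O)c(OC)c2)ccc1O | target

## Step count and least certain steps

Total: 10 steps. Longest linear sequence: 8 steps (steps 1, 3, 4, 6, 7, 8, 9, 10).

**Step 8 (proposed new method).** Epimerisation at C8 may be slower than hydride transfer, which would leave a plain kinetic resolution. The amine may move the double bond into conjugation with the ketone. The catalyst may prefer the ketone enantiomer that gives the wrong C7/C8 pairing. Turnover on a hindered, electron-rich ketone may be slow. The fallback gives up the dynamic step for established reactions; it sets out from 12 and rejoins at 16.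
- The alkene of 12 is hydrogenated with [Ir(cod)(PCy3)(py)]PF6 and H2 before the ester is touched, giving saturated keto ester F1, in which the quaternary centre blocks any double-bond migration.
- TFA and then warming remove the ester through keto acid F2, and brief DBU treatment equilibrates C8 to the racemic trans ketone F3.
- Transfer hydrogenation with RuCl[(S,S)-TsDPEN](p-cymene) and HCO2H/Et3N is then run as a kinetic resolution to about half conversion. Catalyst preference (7S) and Felkin–Anh preference coincide only for the (3R,4R) enantiomer, which should give 16, while the (3S,4S) ketone F4 is left and removed by chromatography.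
- The price is half of the material. The detour also keeps the electron-rich styrene away from the acid of step 7.

**Step 6 (key step).** Copper-free coupling of the aryl iodide with the terminal alkyne, loss of propargyl alkoxide by retro-oxa-Michael cleavage followed by polymerisation of the resulting acrylate, or protonation of the alkenylpalladium intermediate (cyclisation without arylation) may compete. The fallback separates ring closure from arylation; it sets out from 8 and returns at 12.
- Iodocarbocyclisation of 8 (I2, Ti(OtBu)4, CH2Cl2) closes the ring by anti addition of the enolate carbon and iodine across the alkyne and gives vinyl iodide F5.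
- Suzuki–Miyaura coupling of F5 with commercial [4-(benzyloxy)-3-methoxyphenyl]boronic acid (Pd(PPh3)4, K2CO3, dioxane/water) should give 12 with retention of the alkene geometry.

**Step 3.** The acetylide end of dianion 6 may add to the aldehyde, enolisation may be incomplete, or the enolate may expel the propargyloxy group on warming. The fallback masks the alkyne; it sets out from 2 and 5 and returns at 7.
- Commercial 3-(trimethylsilyl)prop-2-yn-1-ol is added to 2 under PBu3 catalysis (no alkoxide, so the C–Si bond survives) to give silyl ester F6.
- Aldol addition of F6 to 5 with LiN(iPr)2 (1.05 equiv) gives silylated aldol F7.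
- K2CO3 in MeOH removes the silyl group and gives 7.

**Step 7.** Acid may move the exocyclic double bond into conjugation with the ketone, induce cationic oligomerisation of the electron-rich styrene, or partly cleave the hindered syringyl benzyl ether. The fallback cleaves the ester without protic acid; it sets out from 12 and returns at 13 and hence 14.
- TMSOTf and 2,6-lutidine in CH2Cl2 at 0 °C convert the tert-butyl ester into trimethylsilyl ester F8 (the ketone of 12 has no alpha-hydrogen to silylate).
- Methanolysis gives 13, which is decarboxylated by warming in toluene as before.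

**Step 10.** Once the syringyl phenol is unmasked, over-reduction with loss of the benzylic C7–O bond may set in. The fallback shields the carbinol; it sets out from 16 and returns at 17.
- TBSCl and imidazole in DMF give silyl ether F9.
- Hydrogenolysis (H2, Pd/C, EtOAc) gives diphenol F10.
- Bu4NF buffered with AcOH in THF at 0 °C releases 17.

## Further compounds

F1 | step 8 | tert-butyl 3-[4-(benzyloxy)-3,5-dimethoxybenzoyl]-4-[4-(benzyloxy)-3-methoxybenzyl]tetrahydrofuran-3-carboxylate (racemic, both diastereomers) | COc1cc(CC2COCC2(C(=O)OC(C)(C)C)C(=O)c2cc(OC)c(OCc3ccccc3)c(OC)c2)ccc1OCc1ccccc1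
F2 | step 8 | 3-[4-(benzyloxy)-3,5-dimethoxybenzoyl]-4-[4-(benzyloxy)-3-methoxybenzyl]tetrahydrofuran-3-carboxylic acid (racemic, both diastereomers) | COc1cc(CC2COCC2(C(=O)O)C(=O)c2cc(OC)c(OCc3ccccc3)c(OC)c2)ccc1OCc1ccccc1
F3 | step 8 | [4-(benzyloxy)-3,5-dimethoxyphenyl]{trans-4-[4-(benzyloxy)-3-methoxybenzyl]tetrahydrofuran-3-yl}methanone (racemate, (3R,4R) enantiomer drawn) | COc1cc(C[C@H]2COC[C@@H]2C(=O)c2cc(OC)c(OCc3ccccc3)c(OC)c2)ccc1OCc1ccccc1
F4 | step 8 | [4-(benzyloxy)-3,5-dimethoxyphenyl]{(3S,4S)-4-[4-(benzyloxy)-3-methoxybenzyl]tetrahydrofuran-3-yl}methanone | COc1cc(C[C@@H]2COC[C@H]2C(=O)c2cc(OC)c(OCc3ccccc3)c(OC)c2)ccc1OCc1ccccc1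
F5 | step 6 | tert-butyl 3-[4-(benzyloxy)-3,5-dimethoxybenzoyl]-4-[(Z)-iodomethylidene]tetrahydrofuran-3-carboxylate (racemic) | I/C=C1\COCC1(C(=O)OC(C)(C)C)C(=O)c1cc(OC)c(OCc2ccccc2)c(OC)c1
F6 | step 3 | tert-butyl 3-{[3-(trimethylsilyl)prop-2-yn-1-yl]oxy}propanoate | C[Si](C)(C)C#CCOCCC(=O)OC(C)(C)C
F7 | step 3 | tert-butyl 3-[4-(benzyloxy)-3,5-dimethoxyphenyl]-3-hydroxy-2-({[3-(trimethylsilyl)prop-2-yn-1-yl]oxy}methyl)propanoate (racemic, syn/anti mixture) | C[Si](C)(C)C#CCOCC(C(=O)OC(C)(C)C)C(O)c1cc(OC)c(OCc2ccccc2)c(OC)c1
F8 | step 7 | trimethylsilyl 3-[4-(benzyloxy)-3,5-dimethoxybenzoyl]-4-[(Z)-4-(benzyloxy)-3-methoxybenzylidene]tetrahydrofuran-3-carboxylate (racemic) | COc1cc(/C=C2\COCC2(C(=O)O[Si](C)(C)C)C(=O)c2cc(OC)c(OCc3ccccc3)c(OC)c2)ccc1OCc1ccccc1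
F9 | step 10 | tert-butyldimethylsilyl ether of 16 at the C7 hydroxyl | COc1cc(C[C@H]2COC[C@@H]2[C@H](O[Si](C)(C)C(C)(C)C)c2cc(OC)c(OCc3ccccc3)c(OC)c2)ccc1OCc1ccccc1
F10 | step 10 | tert-butyldimethylsilyl ether of 17 at the C7 hydroxyl | COc1cc(C[C@H]2COC[C@@H]2[C@H](O[Si](C)(C)C(C)(C)C)c2cc(OC)c(O)c(OC)c2)ccc1O
A1 | alternative 1 | benzylic C7 boronate, (S,S)-1,2-dicyclohexylethane-1,2-diol ester, with boron in place of the C7 hydroxyl of 16 | COc1cc(C[C@H]2COC[C@@H]2[C@H](B2O[C@@H](C3CCCCC3)[C@H](C3CCCCC3)O2)c2cc(OC)c(OCc3ccccc3)c(OC)c2)ccc1OCc1ccccc1
A2 | alternative 1 | trans-4-[4-(benzyloxy)-3-methoxybenzyl]tetrahydrofuran-3-ylboronic acid (S,S)-1,2-dicyclohexylethane-1,2-diol ester (boron on C8) | COc1cc(C[C@H]2COC[C@@H]2B2O[C@@H](C3CCCCC3)[C@H](C3CCCCC3)O2)ccc1OCc1ccccc1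
A3 | alternative 1 | dichloromethyllithium | [Li]C(Cl)Cl
A4 | alternative 1 | [4-(benzyloxy)-3,5-dimethoxyphenyl]magnesium bromide | COc1cc([Mg]Br)cc(OC)c1OCc1ccccc1
A5 | alternative 2 | di-(−)-menthyl succinate | O=C(CCC(=O)O[C@@H]1C[C@H](C)CC[C@H]1C(C)C)O[C@@H]1C[C@H](C)CC[C@H]1C(C)C
A6 | alternative 2 | bis(bromomethyl) ether | BrCOCBr
A7 | alternative 2 | di-(−)-menthyl (3R,4R)-tetrahydrofuran-3,4-dicarboxylate | O=C(O[C@@H]1C[C@H](C)CC[C@H]1C(C)C)[C@H]1COC[C@@H]1C(=O)O[C@@H]1C[C@H](C)CC[C@H]1C(C)C
A8 | alternative 3 | (R)-5-[4-(benzyloxy)-3-methoxybenzyl]-4,5-dihydro-1,3-dioxepine | COc1cc(C[C@H]2COCOC=C2)ccc1OCc1ccccc1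
A9 | alternative 3 | (3R,4R)-4-[4-(benzyloxy)-3-methoxybenzyl]tetrahydrofuran-3-carbaldehyde (trans) | COc1cc(C[C@H]2COC[C@@H]2C=O)ccc1OCc1ccccc1
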